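## Retrosynthetic overview

1. The 2H‑pyran ring is closed last, by oxidative oxa‑6π cyclisation of an aryl prenyl group in a methylene‑bridged, prenylated dimer; no preformed chromene is used.
2. The methylene bridge comes from an oxidised ring C‑methyl group: an exocyclic enone made from the dearomatised monomer is trapped by 3‑prenylphlorisobutyrophenone, so no formaldehyde is needed.
3. The dearomatised monomer comes from an enantioselective, desymmetrising dearomative C‑prenylation of Cs‑symmetric 3,5‑dimethylphlorisobutyrophenone; this sets the only stereocentre.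
4. Both phenols come from phlorisobutyrophenone by C‑methylation or C‑prenylation; phlorisobutyrophenone comes from phloroglucinol and isobutyryl chloride.
5. Ring order: the benzene rings are bought, ring A is dearomatised in step 3, and the pyran ring is formed in the last operation (step 5).

Assumption 1: enolised β‑triketones are drawn and named in the enol form of the target SMILES, and CIP descriptors refer to that form.
Assumption 2: the ligand enantiomer that gives (4R)‑7 is the one used in step 3; the sense of induction is to be measured.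

## Route

Step 1
Reactants: 1 phloroglucinol; 2 isobutyryl chloride
Product: 3 phlorisobutyrophenone, 2‑methyl‑1‑(2,4,6‑trihydroxyphenyl)propan‑1‑one
Conditions: AlCl3 (3.5 eq), PhNO2/CH2Cl2, 0 → 40 °C; aq. HCl
Reagents that add atoms: isobutyryl chloride 2, CC(C)C(Cl)=O
Why: Friedel–Crafts acylation of the C3‑symmetric triol stops after one acyl group because the aluminium‑chelated product is deactivated.

Step 2
Reactants: 3 phlorisobutyrophenone; 4 iodomethane
Product: 5 2‑methyl‑1‑(2,4,6‑trihydroxy‑3,5‑dimethylphenyl)propan‑1‑one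
Conditions: NaOMe (2.2 eq), MeI (2.1 eq), MeOH, 0 °C → rt; aq. HCl; chromatography
Reagents that add atoms: iodomethane 4, CI
Why: Phenolate C‑alkylation with soft MeI in protic MeOH takes the two unsubstituted ring carbons first, each followed by re‑aromatisation, and about two equivalents of MeI stop it before the slower dearomatising third methylation.

Step 3
Reactants: 5 2‑methyl‑1‑(2,4,6‑trihydroxy‑3,5‑dimethylphenyl)propan‑1‑one; 6 prenyl acetate
Product: 7 (4R)‑3,5‑dihydroxy‑4,6‑dimethyl‑4‑(3‑methylbut‑2‑en‑1‑yl)‑2‑(2‑methylpropanoyl)cyclohexa‑2,5‑dien‑1‑one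
Conditions: Pd2(dba)3·CHCl3 (2.5 mol%), DACH‑phenyl Trost ligand (7.5 mol%) of the appropriate hand, Et3N (1.1 eq), 6 (1.0 eq, slow addition), CH2Cl2, 0 °C → rt; aq. HCl
Reagents that add atoms: prenyl acetate 6, CC(=O)OCC=C(C)C
Why: Proposed new method: a Tsuji–Trost asymmetric allylic alkylation run as a desymmetrising dearomatisation, in which the Cs‑symmetric phenolate of 5 attacks the unsubstituted terminus of the (π‑prenyl)Pd–ligand cation through one enantiotopic face of either methyl‑bearing ring carbon, so the ligand sets the quaternary stereocentre, while any O‑prenyl ether re‑ionises on Pd(0) and drains to the irreversible C‑alkylation; the closest known reaction types are Pd/Trost‑ligand allylic dearomatisation of phenols and naphthols and racemic Pd‑catalysed dearomative prenylation of acylphloroglucinols.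

Step 4
Reactants: 3 phlorisobutyrophenone; 8 prenyl bromide
Product: 9 2‑methyl‑1‑[2,4,6‑trihydroxy‑3‑(3‑methylbut‑2‑en‑1‑yl)phenyl]propan‑1‑one
Conditions: prenyl bromide (1.0 eq), 5% aq. KOH, 0 °C; aq. HCl; chromatography
Reagents that add atoms: prenyl bromide 8, CC(C)=CCBr
Why: Phenolate C‑alkylation in water, where hydrogen bonding to the phenoxide oxygens suppresses O‑alkylation, puts one prenyl group on one of the two equivalent free ring carbons; the 3,5‑diprenyl by‑product is separated.

Step 5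
Reactants: 7 (4R)‑dearomatised monomer; 9 3‑prenylphlorisobutyrophenone
Product: 13 target CNP0319758.1, via exocyclic enone 10 (not isolated), via prenylated dimer 11 (not isolated), via o‑quinone methide 12 (not isolated)
Conditions: 7 (1.1 eq), 9 (1.0 eq), TEMPO (1.0 eq), Ag2O (1.05 eq), PhMe, 0 °C → rt, 2 h; then DDQ (1.05 eq), same flask, rt, 30 min
Reagents that add atoms: none
Why: Proposed new method: a biomimetic double dehydrogenation in one flask, in which Ag2O/TEMPO turns the ring C‑methyl group of 7 into exocyclic enone 10 (enol oxidation, TEMPO trapping, elimination), the only free ring carbon of 9 adds to it (Friedel–Crafts/Michael) to give 11, and DDQ then abstracts hydride from the benzylic‑allylic CH2 of the aryl prenyl group to give o‑quinone methide 12, which closes by oxa‑6π electrocyclisation onto the oxygen para to the acyl group, the quaternary stereocentre staying untouched; the closest known reaction types are TEMPO/Ag2O generation of such enones from C‑methylated dearomatised acylphloroglucinols for hetero‑Diels–Alder trapping, Michael addition of acylphloroglucinols to alkylidene β‑triketones, and DDQ cyclisation of o‑prenylphenols to 2,2‑dimethylchromenes.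

## Compound list

1 | phloroglucinol (benzene‑1,3,5‑triol) | Oc1cc(O)cc(O)c1 | starting material
2 | isobutyryl chloride | CC(C)C(Cl)=O | starting material
3 | phlorisobutyrophenone, 2‑methyl‑1‑(2,4,6‑trihydroxyphenyl)propan‑1‑one | CC(C)C(=O)c1c(O)cc(O)cc1O | intermediate
4 | iodomethane | CI | starting material
5 | 2‑methyl‑1‑(2,4,6‑trihydroxy‑3,5‑dimethylphenyl)propan‑1‑one | CC(C)C(=O)c1c(O)c(C)c(O)c(C)c1O | intermediate
6 | prenyl acetate (3‑methylbut‑2‑en‑1‑yl acetate) | CC(=O)OCC=C(C)C | starting material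
7 | (4R)‑3,5‑dihydroxy‑4,6‑dimethyl‑4‑(3‑methylbut‑2‑en‑1‑yl)‑2‑(2‑methylpropanoyl)cyclohexa‑2,5‑dien‑1‑one | CC(C)=CC[C@]1(C)C(O)=C(C)C(=O)C(C(=O)C(C)C)=C1O | intermediate
8 | prenyl bromide (1‑bromo‑3‑methylbut‑2‑ene) | CC(C)=CCBr | starting material
9 | 2‑methyl‑1‑[2,4,6‑trihydroxy‑3‑(3‑methylbut‑2‑en‑1‑yl)phenyl]propan‑1‑one | CC(C)C(=O)c1c(O)cc(O)c(CC=C(C)C)c1O | intermediate
10 | (6S)‑5‑hydroxy‑6‑methyl‑2‑methylidene‑6‑(3‑methylbut‑2‑en‑1‑yl)‑4‑(2‑methylpropanoyl)cyclohex‑4‑ene‑1,3‑dione (same spatial arrangement as 7; the descriptor changes by CIP priority only) | CC(C)=CC[C@]1(C)C(=O)C(=C)C(=O)C(C(=O)C(C)C)=C1O | intermediate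
11 | (4R)‑6‑{[2,4,6‑trihydroxy‑3‑(3‑methylbut‑2‑en‑1‑yl)‑5‑(2‑methylpropanoyl)phenyl]methyl}‑3,5‑dihydroxy‑4‑methyl‑4‑(3‑methylbut‑2‑en‑1‑yl)‑2‑(2‑methylpropanoyl)cyclohexa‑2,5‑dien‑1‑one | CC(C)=CC[C@]1(C)C(O)=C(Cc2c(O)c(C(=O)C(C)C)c(O)c(CC=C(C)C)c2O)C(=O)C(C(=O)C(C)C)=C1O | intermediate
12 | (4R)‑6‑{[(5Z)‑2,4‑dihydroxy‑5‑(3‑methylbut‑2‑en‑1‑ylidene)‑3‑(2‑methylpropanoyl)‑6‑oxocyclohexa‑1,3‑dien‑1‑yl]methyl}‑3,5‑dihydroxy‑4‑methyl‑4‑(3‑methylbut‑2‑en‑1‑yl)‑2‑(2‑methylpropanoyl)cyclohexa‑2,5‑dien‑1‑one | CC(C)=CC[C@]1(C)C(O)=C(CC2=C(O)C(C(=O)C(C)C)=C(O)/C(=C/C=C(C)C)C2=O)C(=O)C(C(=O)C(C)C)=C1O | intermediate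
13 | (4R)‑6‑{[5,7‑dihydroxy‑2,2‑dimethyl‑6‑(2‑methylpropanoyl)‑2H‑chromen‑8‑yl]methyl}‑3,5‑dihydroxy‑4‑methyl‑4‑(3‑methylbut‑2‑en‑1‑yl)‑2‑(2‑methylpropanoyl)cyclohexa‑2,5‑dien‑1‑one | CC(C)=CC[C@]1(C)C(O)=C(Cc2c(O)c(C(=O)C(C)C)c(O)c3c2OC(C)(C)C=C3)C(=O)C(C(=O)C(C)C)=C1O | target

## Step count and risks

Total steps: 5. Longest linear sequence: 4 (steps 1, 2, 3, 5).

**Step 3 (most likely to fail).** The risks are low enantioselectivity in the desymmetrisation, an unknown sense of induction, O‑prenylation, and a second prenylation of 7. The fallback sets out from 5 and comes back at 7, replacing catalyst control by racemic synthesis and resolution. 5 is C‑prenylated without a chiral catalyst (prenyl bromide 8, NaOMe, MeOH, 0 °C) to give racemic 7 F1. Preparative chiral SFC on a polysaccharide phase then separates 7 from the unwanted (4S)‑enantiomer F2.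

**Step 5.** The risks are over‑oxidation of 11 at the bridging CH2, hetero‑Diels–Alder capture of 10 by a prenyl alkene, and pyran closure onto the oxygen ortho to the acyl group. The fallback sets out from 3 (with 7 kept in hand) and comes back at 13; the pyran ring is made first and non‑oxidatively, with its regiochemistry fixed by construction. 3 is O‑alkylated at the 4‑hydroxyl with 3‑chloro‑3‑methylbut‑1‑yne (K2CO3, KI, cat. CuI, acetone) to give 1‑[2,6‑dihydroxy‑4‑(2‑methylbut‑3‑yn‑2‑yloxy)phenyl]‑2‑methylpropan‑1‑one F3. Heating F3 (xylene, 130 °C) triggers a propargyl Claisen rearrangement, 1,5‑H shift and oxa‑6π closure to give 1‑(5,7‑dihydroxy‑2,2‑dimethyl‑2H‑chromen‑6‑yl)‑2‑methylpropan‑1‑one F4. Its pyran oxygen is necessarily the one para to the acyl group. Enone 10 is then generated from 7 (TEMPO, Ag2O, PhMe) in the presence of F4, whose only free ring carbon (C‑8) adds to give 13 directly.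

**Step 2.** The risk is a mixture of mono‑, di‑ and trimethyl homologues that is hard to separate. The fallback sets out from 1 and comes back at 5; the two C1 units are introduced as formyl groups and the acyl group is added last. Double Vilsmeier–Haack formylation of 1 (POCl3, DMF, EtOAc; then H2O) gives 2,4,6‑trihydroxybenzene‑1,3‑dicarbaldehyde F5. Hydrogenolysis of both formyl groups (H2, Pd/C, AcOH) gives 2,4‑dimethylbenzene‑1,3,5‑triol F6. Friedel–Crafts acylation of F6 with 2 (AlCl3, PhNO2) at its only free ring position gives 5.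

## Further compounds

F1 | step 3 | racemic 3,5‑dihydroxy‑4,6‑dimethyl‑4‑(3‑methylbut‑2‑en‑1‑yl)‑2‑(2‑methylpropanoyl)cyclohexa‑2,5‑dien‑1‑one | CC(C)=CCC1(C)C(O)=C(C)C(=O)C(C(=O)C(C)C)=C1O
F2 | step 3 | (4S)‑3,5‑dihydroxy‑4,6‑dimethyl‑4‑(3‑methylbut‑2‑en‑1‑yl)‑2‑(2‑methylpropanoyl)cyclohexa‑2,5‑dien‑1‑one | CC(C)=CC[C@@]1(C)C(O)=C(C)C(=O)C(C(=O)C(C)C)=C1O
F3 | step 5 | 1‑[2,6‑dihydroxy‑4‑(2‑methylbut‑3‑yn‑2‑yloxy)phenyl]‑2‑methylpropan‑1‑one | CC(C)C(=O)c1c(O)cc(OC(C)(C)C#C)cc1O
F4 | step 5 | 1‑(5,7‑dihydroxy‑2,2‑dimethyl‑2H‑chromen‑6‑yl)‑2‑methylpropan‑1‑one | CC(C)C(=O)c1c(O)cc2OC(C)(C)C=Cc2c1O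
F5 | step 2 | 2,4,6‑trihydroxybenzene‑1,3‑dicarbaldehyde | O=Cc1c(O)cc(O)c(C=O)c1O
F6 | step 2 | 2,4‑dimethylbenzene‑1,3,5‑triol | Cc1c(O)cc(O)c(C)c1O
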